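The target is cut at the C2–C1′ bond between the pyran ring and ring B, not at the usual O1–C2 bond. C2 is treated as the β-carbon of a C4 ketone: a Rh-catalysed enantioselective 1,4-addition of an arylboronic acid to a flat, achiral 8-prenylchromone joins the two halves and sets C2, the only stereocentre, in one operation. The precursor, ethyl 5-methoxy-8-prenyl-4-oxochromen-7-yl carbonate, comes without regiochemical ambiguity from symmetric 5-methoxyresorcinol, the prenyl group entering between the oxygens that become O1 and O7. The C4 oxygen is then erased in one pot through the para-quinone methide that O7, para to C4a, makes accessible.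

Key step: step 7

The target SMILES is read as the (2R)-flavan (priorities at C2: O1 > C1′ > C3 > H). Abbreviations: MOM = methoxymethyl; prenyl = 3-methylbut-2-en-1-yl.

Assumption: the sense of induction in step 7 is taken from the established stereochemical model for Rh/biaryl-bisphosphine 1,4-additions to cyclohex-2-enone ((S)-ligand gives the (S)-β-aryl ketone, which maps onto the (2S)-chromanone), so the (R)-ligand is specified for the (2R) series; should a first run show the opposite sense, the antipodal ligand is used with no other change.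

Step 1
Reactants: 1 5-methoxybenzene-1,3-diol
Product: 2 1-methoxy-3,5-bis(methoxymethoxy)benzene
Conditions: MOMCl (2.5 equiv), i-Pr2NEt, CH2Cl2, 0 °C to rt
Reagents that add atoms: chloromethyl methyl ether (MOMCl), COCCl
Why: Base-mediated O-alkylation (Williamson-type MOM protection) of the two equivalent phenols should be clean and installs the two ortho-directing groups used in steps 2 and 3; no stereocentre is formed.

Step 2
Reactants: 2 1-methoxy-3,5-bis(methoxymethoxy)benzene
Product: 4 5-methoxy-1,3-bis(methoxymethoxy)-2-(3-methylbut-2-en-1-yl)benzene, via aryllithium 3 (not isolated)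
Conditions: n-BuLi, THF, 0 °C to rt; then CuI (10 mol %), prenyl bromide, −78 °C to rt
Reagents that add atoms: prenyl bromide (1-bromo-3-methylbut-2-ene), CC(C)=CCBr
Why: Directed ortho-metalation should take the ring C–H flanked by both OMOM groups (cooperative chelation), and copper-assisted SN2 alkylation of the aryllithium then places the prenyl group between the two oxygens that become O1 and O7; no stereocentre is formed.

Step 3
Reactants: 4 5-methoxy-1,3-bis(methoxymethoxy)-2-(3-methylbut-2-en-1-yl)benzene
Product: 7 1-[6-methoxy-2,4-bis(methoxymethoxy)-3-(3-methylbut-2-en-1-yl)phenyl]ethan-1-one, via aryllithium 5 (not isolated), via tetrahedral lithium adduct 6 (not isolated)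
Conditions: n-BuLi, TMEDA, THF, −20 to 0 °C; then MeC(O)N(OMe)Me, −78 °C to rt; H2O
Reagents that add atoms: N-methoxy-N-methylacetamide, CC(=O)N(C)OC
Why: A second directed ortho-metalation can only take the two remaining ring positions, which are equivalent and each flanked by OMOM and OMe, and the Weinreb ketone synthesis stops at the ketone because the chelated tetrahedral adduct survives until the quench; the carbinol centre of the adduct is lost on collapse, so no stereocentre remains.

Step 4
Reactants: 7 1-[6-methoxy-2,4-bis(methoxymethoxy)-3-(3-methylbut-2-en-1-yl)phenyl]ethan-1-one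
Product: 9 7-hydroxy-5-methoxy-8-(3-methylbut-2-en-1-yl)-4H-chromen-4-one, via enaminone 8 (not isolated)
Conditions: Me2NCH(OMe)2, toluene, 105 °C, evaporate; then conc. HCl, MeOH, rt to 40 °C
Reagents that add atoms: N,N-dimethylformamide dimethyl acetal, COC(OC)N(C)C
Why: Condensation of the methyl ketone with the amide acetal gives the enaminone, and acid then cleaves both MOM ethers so that the only free ortho-hydroxyl (the other ortho position carries OMe) adds 6-endo to the β-carbon and expels dimethylamine (enaminone route to chromones), which places O1 next to the prenyl-bearing carbon; no stereocentre is formed.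

Step 5
Reactants: 9 7-hydroxy-5-methoxy-8-(3-methylbut-2-en-1-yl)-4H-chromen-4-one
Product: 10 ethyl 5-methoxy-8-(3-methylbut-2-en-1-yl)-4-oxo-4H-chromen-7-yl carbonate
Conditions: ClCO2Et, Et3N, CH2Cl2, 0 °C
Reagents that add atoms: ethyl chloroformate, CCOC(=O)Cl
Why: O-Acylation of the single phenol (ethoxycarbonylation) gives a neutral, mildly electron-withdrawing 7-substituent that keeps the chromone electrophilic in step 7 and later serves as the trigger for the deoxygenation in step 8; no stereocentre is formed.

Step 6
Reactants: 11 3-bromo-5-methoxyphenol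
Product: 12 (3-hydroxy-5-methoxyphenyl)boronic acid
Conditions: XPhos Pd G2 (1 mol %), XPhos (2 mol %), B2(OH)4, KOAc, EtOH, 80 °C
Reagents that add atoms: tetrahydroxydiboron, OB(O)B(O)O
Why: Pd-catalysed Miyaura-type borylation of the aryl bromide with tetrahydroxydiboron should give the boronic acid directly and tolerates the free phenol; no stereocentre is formed.

Step 7
Reactants: 10 ethyl 5-methoxy-8-(3-methylbut-2-en-1-yl)-4-oxo-4H-chromen-7-yl carbonate, 12 (3-hydroxy-5-methoxyphenyl)boronic acid
Product: 13 ethyl (2R)-2-(3-hydroxy-5-methoxyphenyl)-5-methoxy-8-(3-methylbut-2-en-1-yl)-4-oxo-3,4-dihydro-2H-chromen-7-yl carbonate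
Conditions: [RhCl(C2H4)2]2 (1.5 mol %), (R)-MeO-F12-BIPHEP (3.3 mol %), KOH (10 mol %), 12 (2 equiv), toluene/H2O 10:1, 30 °C
Reagents that add atoms: none
Why: In this Hayashi–Miyaura reaction the aryl group of 12 is transferred to a Rh(I)–OH complex, the aryl–Rh species binds the C2=C3 bond of 10 and inserts it with aryl going to C2 and Rh to C3 (oxa-π-allyl rhodium enolate), and water releases the chromanone and regenerates Rh–OH. The closest known reaction type is the Rh/bisphosphine-catalysed enantioselective 1,4-addition of arylboronic acids to chromones, which is known for 5,7-dioxygenated chromones. No ring is closed: the step forms the C2–C1′ bond on the preformed pyranone ring and turns the planar, achiral chromone into the chiral chromanone. C2 is set under catalyst control, the C2-symmetric biaryl bisphosphine shielding one enantioface of the bound enone in the insertion step, and the (R)-ligand is expected to give (2R) as stated in the assumption. The step needs 1,4- over 1,2-addition and reaction at the enone only, which the soft aryl–Rh(I) species secures because it neither inserts the unactivated trisubstituted prenyl alkene nor attacks the carbonate. It also needs protonation of the rhodium enolate before it can expel the aryloxide (ring opening to a chalcone would erase C2), which the water co-solvent, the near-neutral medium and the low temperature allowed by the electron-poor ligand should secure, while the excess of 12 offsets protodeboronation.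

Step 8
Reactants: 13 ethyl (2R)-2-(3-hydroxy-5-methoxyphenyl)-5-methoxy-8-(3-methylbut-2-en-1-yl)-4-oxo-3,4-dihydro-2H-chromen-7-yl carbonate
Product: 17 (2R)-2-(3-hydroxy-5-methoxyphenyl)-5-methoxy-8-(3-methylbut-2-en-1-yl)-3,4-dihydro-2H-chromen-7-ol, via flavan-4-ol carbonate 14 (not isolated), via flavan-4,7-diol 15 (not isolated), via para-quinone methide 16 (not isolated)
Conditions: NaBH4 (6 equiv), THF/H2O 1:1, 0 °C, then 40 °C; aq NH4Cl
Reagents that add atoms: none
Why: Borohydride should first reduce the C4 ketone in the cold, the alkaline medium then cleaves the aryl carbonate, and the 7-phenoxide, para to C4a, expels the C4 oxygen to give a para-quinone methide that takes a second hydride at C4 (NaBH4 deoxygenation of para-acyloxyaryl ketones via a quinone methide); C2 is not touched because the ketone is reduced before base can open the ring, and C4 ends as CH2.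

Compound list
1 | 5-methoxybenzene-1,3-diol (5-methoxyresorcinol) | COc1cc(O)cc(O)c1 | starting material
2 | 1-methoxy-3,5-bis(methoxymethoxy)benzene | COCOc1cc(OC)cc(OCOC)c1 | intermediate
3 | [4-methoxy-2,6-bis(methoxymethoxy)phenyl]lithium | [Li]c1c(OCOC)cc(OC)cc1OCOC | intermediate
4 | 5-methoxy-1,3-bis(methoxymethoxy)-2-(3-methylbut-2-en-1-yl)benzene | COCOc1cc(OC)cc(OCOC)c1CC=C(C)C | intermediate
5 | [6-methoxy-2,4-bis(methoxymethoxy)-3-(3-methylbut-2-en-1-yl)phenyl]lithium | [Li]c1c(OC)cc(OCOC)c(CC=C(C)C)c1OCOC | intermediate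
6 | lithium 1-[methoxy(methyl)amino]-1-[6-methoxy-2,4-bis(methoxymethoxy)-3-(3-methylbut-2-en-1-yl)phenyl]ethan-1-olate (tetrahedral adduct, racemic at the carbinol carbon) | CC(O[Li])(N(C)OC)c1c(OC)cc(OCOC)c(CC=C(C)C)c1OCOC | intermediate
7 | 1-[6-methoxy-2,4-bis(methoxymethoxy)-3-(3-methylbut-2-en-1-yl)phenyl]ethan-1-one | CC(=O)c1c(OC)cc(OCOC)c(CC=C(C)C)c1OCOC | intermediate
8 | (E)-3-(dimethylamino)-1-[6-methoxy-2,4-bis(methoxymethoxy)-3-(3-methylbut-2-en-1-yl)phenyl]prop-2-en-1-one | CN(C)/C=C/C(=O)c1c(OC)cc(OCOC)c(CC=C(C)C)c1OCOC | intermediate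
9 | 7-hydroxy-5-methoxy-8-(3-methylbut-2-en-1-yl)-4H-chromen-4-one | COc1cc(O)c(CC=C(C)C)c2occc(=O)c12 | intermediate
10 | ethyl 5-methoxy-8-(3-methylbut-2-en-1-yl)-4-oxo-4H-chromen-7-yl carbonate | CCOC(=O)Oc1cc(OC)c2c(=O)ccoc2c1CC=C(C)C | intermediate
11 | 3-bromo-5-methoxyphenol | COc1cc(O)cc(Br)c1 | starting material
12 | (3-hydroxy-5-methoxyphenyl)boronic acid | COc1cc(O)cc(B(O)O)c1 | intermediate
13 | ethyl (2R)-2-(3-hydroxy-5-methoxyphenyl)-5-methoxy-8-(3-methylbut-2-en-1-yl)-4-oxo-3,4-dihydro-2H-chromen-7-yl carbonate | COc1cc(O)cc([C@H]2CC(=O)c3c(OC)cc(OC(=O)OCC)c(CC=C(C)C)c3O2)c1 | intermediate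
14 | ethyl (2R)-4-hydroxy-2-(3-hydroxy-5-methoxyphenyl)-5-methoxy-8-(3-methylbut-2-en-1-yl)-3,4-dihydro-2H-chromen-7-yl carbonate (either C4 epimer, the 2,4-cis one expected to prevail; C4 is lost later) | COc1cc(O)cc([C@H]2CC(O)c3c(OC)cc(OC(=O)OCC)c(CC=C(C)C)c3O2)c1 | intermediate
15 | (2R)-2-(3-hydroxy-5-methoxyphenyl)-5-methoxy-8-(3-methylbut-2-en-1-yl)-3,4-dihydro-2H-chromene-4,7-diol (present as its phenoxide; C4 epimers) | COc1cc(O)cc([C@H]2CC(O)c3c(OC)cc(O)c(CC=C(C)C)c3O2)c1 | intermediate
16 | (2R)-2-(3-hydroxy-5-methoxyphenyl)-5-methoxy-8-(3-methylbut-2-en-1-yl)-2,3-dihydro-7H-chromen-7-one (para-quinone methide, C4=C4a) | COc1cc(O)cc([C@H]2CC=C3C(OC)=CC(=O)C(CC=C(C)C)=C3O2)c1 | intermediate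
17 | (2R)-2-(3-hydroxy-5-methoxyphenyl)-5-methoxy-8-(3-methylbut-2-en-1-yl)-3,4-dihydro-2H-chromen-7-ol | COc1cc(O)cc([C@H]2CCc3c(OC)cc(O)c(CC=C(C)C)c3O2)c1 | target

Total step count: 8. Longest linear sequence: 7 (steps 1–5, 7, 8); step 6 is the side branch.

Steps most likely to fail

Step 7. The insertion into the electron-rich, peri-substituted chromone may be slow, so that protodeboronation of 12 wins. Alternatively the rhodium enolate may open the ring, or the facial selectivity may be insufficient. The fallback gives up the C2–C1′ disconnection for a ketone reduction and C–O ring closure; it sets out from 4 and returns at 17. Lithiation of 4 as in step 3 and a DMF quench should give 6-methoxy-2,4-bis(methoxymethoxy)-3-(3-methylbut-2-en-1-yl)benzaldehyde F1. Claisen–Schmidt condensation (KOH, EtOH) with commercial 1-(3-hydroxy-5-methoxyphenyl)ethan-1-one should give (E)-1-(3-hydroxy-5-methoxyphenyl)-3-[6-methoxy-2,4-bis(methoxymethoxy)-3-(3-methylbut-2-en-1-yl)phenyl]prop-2-en-1-one F2. Conjugate reduction with Stryker's reagent, which leaves the prenyl group alone, should give 1-(3-hydroxy-5-methoxyphenyl)-3-[6-methoxy-2,4-bis(methoxymethoxy)-3-(3-methylbut-2-en-1-yl)phenyl]propan-1-one F3. CBS reduction with (R)-Me-CBS and BH3·SMe2 should give (1S)-1-(3-hydroxy-5-methoxyphenyl)-3-[6-methoxy-2,4-bis(methoxymethoxy)-3-(3-methylbut-2-en-1-yl)phenyl]propan-1-ol F4. HCl in MeOH at rt should remove both MOM groups to give 2-[(3S)-3-hydroxy-3-(3-hydroxy-5-methoxyphenyl)propyl]-5-methoxy-3-(3-methylbut-2-en-1-yl)benzene-1,3-diol... more precisely 4-[(3S)-3-hydroxy-3-(3-hydroxy-5-methoxyphenyl)propyl]-5-methoxy-2-(3-methylbut-2-en-1-yl)benzene-1,3-diol F5. An intramolecular Mitsunobu reaction (PPh3, DIAD, THF, high dilution) should then close O1–C2 with inversion; only the hydroxyl ortho to the chain can form the six-membered ring, and the product is 17.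

Step 8. Carbonate cleavage may outrun ketone reduction, so that the 7-phenoxide chromanone opens to the chalcone and C2 erodes. The sequence may also stall at the flavan-4-ol, or the quinone methide may lose a C3 proton to give the flav-3-ene instead of taking hydride. The fallback replaces the anionic quinone-methide pathway by a cationic deoxygenation with the carbonate kept on; it sets out from 13 and returns at 17. Luche-type reduction (NaBH4, CeCl3·7H2O, MeOH, −40 °C) should allow 14 to be isolated. Ionic hydrogenation (Et3SiH, TFA, CH2Cl2, −40 °C) of the benzylic cation, stabilised by the 5- and 7-oxygens, should give ethyl (2R)-2-(3-hydroxy-5-methoxyphenyl)-5-methoxy-8-(3-methylbut-2-en-1-yl)-3,4-dihydro-2H-chromen-7-yl carbonate F6; the carbonate keeps O7 from adding to the prenyl group under acid. K2CO3 in MeOH at rt then frees the phenol to give 17.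

Step 3. Deprotonation at the benzylic and allylic CH2 of the prenyl group may compete with ring metalation, or the hindered aryllithium may be quenched by proton transfer from the amide. The fallback generates the same aryllithium by halogen–metal exchange instead of C–H deprotonation; it sets out from 4 and returns at 5. Bromination (NBS, MeCN, −20 °C) at the only free ring position, fixed by symmetry, should give 2-bromo-1-methoxy-3,5-bis(methoxymethoxy)-4-(3-methylbut-2-en-1-yl)benzene F7. Br/Li exchange (n-BuLi, THF, −78 °C), which is faster than any deprotonation, then gives 5, and the route continues to 7 as in step 3.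

Further compounds
F1 | step 7 | 6-methoxy-2,4-bis(methoxymethoxy)-3-(3-methylbut-2-en-1-yl)benzaldehyde | O=Cc1c(OC)cc(OCOC)c(CC=C(C)C)c1OCOC
F2 | step 7 | (E)-1-(3-hydroxy-5-methoxyphenyl)-3-[6-methoxy-2,4-bis(methoxymethoxy)-3-(3-methylbut-2-en-1-yl)phenyl]prop-2-en-1-one | COc1cc(O)cc(C(=O)/C=C/c2c(OC)cc(OCOC)c(CC=C(C)C)c2OCOC)c1
F3 | step 7 | 1-(3-hydroxy-5-methoxyphenyl)-3-[6-methoxy-2,4-bis(methoxymethoxy)-3-(3-methylbut-2-en-1-yl)phenyl]propan-1-one | COc1cc(O)cc(C(=O)CCc2c(OC)cc(OCOC)c(CC=C(C)C)c2OCOC)c1
F4 | step 7 | (1S)-1-(3-hydroxy-5-methoxyphenyl)-3-[6-methoxy-2,4-bis(methoxymethoxy)-3-(3-methylbut-2-en-1-yl)phenyl]propan-1-ol | COc1cc(O)cc([C@@H](O)CCc2c(OC)cc(OCOC)c(CC=C(C)C)c2OCOC)c1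
F5 | step 7 | 4-[(3S)-3-hydroxy-3-(3-hydroxy-5-methoxyphenyl)propyl]-5-methoxy-2-(3-methylbut-2-en-1-yl)benzene-1,3-diol | COc1cc(O)cc([C@@H](O)CCc2c(OC)cc(O)c(CC=C(C)C)c2O)c1
F6 | step 8 | ethyl (2R)-2-(3-hydroxy-5-methoxyphenyl)-5-methoxy-8-(3-methylbut-2-en-1-yl)-3,4-dihydro-2H-chromen-7-yl carbonate | COc1cc(O)cc([C@H]2CCc3c(OC)cc(OC(=O)OCC)c(CC=C(C)C)c3O2)c1
F7 | step 3 | 2-bromo-1-methoxy-3,5-bis(methoxymethoxy)-4-(3-methylbut-2-en-1-yl)benzene | COCOc1cc(OC)c(Br)c(OCOC)c1CC=C(C)C
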